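**Retrosynthetic overview**
1. Target 25 comes from dienamide 24 in one acid step that removes all protecting groups and closes the pyrone by lactonization of a masked 2-oxohex-4-enedioate; the pyrone ring is formed last.
2. 24 comes from the (Z)-enol triflate 21 and acetamidoacrylate 23 (Heck); 21 from β-keto ester 20, from the C1 acid 17, from the C1 nitromethyl compound 16 (nitro as latent carboxyl).
3. Ring B comes from an intramolecular aldol condensation of dialdehyde 13, whose two aldehydes are unmasked from the two alkenes of 12; the resulting enal is oxidized to the C3 acid.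
4. Key C1–C2 bond: intermolecular amine-catalysed Michael addition of pent-4-enal 9 to nitrostyrene 8, which sets both stereocentres at once.
5. Ring order: ring A is bought (6-bromoveratraldehyde), ring B is closed second, the pyrone third.

Assumption: the organocatalyst, the trichloroacetimidate and CDI are bought; bicyclic intermediates carry the target's 1,2-dihydronaphthalene locants (C1 future pyrone carbon, C2 and C3 carboxyl carbons, oxygens on C6 and C7).

The target is (1R,2S), with the pyrone and the C2 carboxyl trans. The C1 descriptor switches from S to R between 21 and 24 only because CIP priorities change; the geometry is unchanged.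

**Step 1**
Reactants: 1 2-bromo-4,5-dimethoxybenzaldehyde
Product: 2 2-bromo-4,5-dihydroxybenzaldehyde
Conditions: BBr3 (3 equiv), CH2Cl2, −78 °C to rt; H2O quench
Reagents that add atoms: none
Why: Lewis-acid cleavage of both aryl methyl ethers by BBr3 leaves the aldehyde and the aryl bromide alone and frees the catechol for an acid-labile ketal.

**Step 2**
Reactants: 2 2-bromo-4,5-dihydroxybenzaldehyde; 3 dichlorodiphenylmethane
Product: 4 6-bromo-2,2-diphenyl-1,3-benzodioxole-5-carbaldehyde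
Conditions: Ph2O, 175 °C, 30 min, N2 sweep
Reagents that add atoms: none
Why: Double O-alkylation of the catechol by the gem-dichloride (ketalization) gives the diphenylmethylene ketal, which survives base, oxidants and palladium and falls only to strong aqueous acid.

**Step 3**
Reactants: 4 6-bromo-2,2-diphenyl-1,3-benzodioxole-5-carbaldehyde; 5 4,4,5,5-tetramethyl-2-vinyl-1,3,2-dioxaborolane
Product: 6 6-ethenyl-2,2-diphenyl-1,3-benzodioxole-5-carbaldehyde
Conditions: Pd(PPh3)4 (3 mol%), K2CO3, dioxane/H2O (4:1), 90 °C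
Reagents that add atoms: none
Why: Suzuki–Miyaura coupling of the ortho-formyl-activated aryl bromide installs the vinyl group that later becomes the C4 aldehyde.

**Step 4**
Reactants: 6 6-ethenyl-2,2-diphenyl-1,3-benzodioxole-5-carbaldehyde; 7 nitromethane
Product: 8 6-ethenyl-5-[(E)-2-nitroethenyl]-2,2-diphenyl-1,3-benzodioxole
Conditions: NH4OAc (0.5 equiv), MeNO2 (solvent), 95 °C
Reagents that add atoms: none
Why: Henry (nitroaldol) condensation with loss of water gives the conjugated E-nitroalkene, the Michael acceptor.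

**Step 5 (key step)**
Reactants: 8 6-ethenyl-5-[(E)-2-nitroethenyl]-2,2-diphenyl-1,3-benzodioxole; 9 pent-4-enal
Product: 10 (2R,3S)-3-(6-ethenyl-2,2-diphenyl-1,3-benzodioxol-5-yl)-4-nitro-2-(prop-2-en-1-yl)butanal
Conditions: (S)-α,α-diphenylprolinol trimethylsilyl ether (10 mol%), 4-nitrophenol (20 mol%), 9 (2 equiv), toluene, 0 °C to rt; crude aldehyde used at once
Reagents that add atoms: none
Why: Hayashi–Jørgensen enamine Michael addition, in which the E-enamine of 9 attacks the nitroalkene through an acyclic synclinal transition state on the face away from the diphenyl(silyloxy)methyl group, so the (S)-catalyst gives the syn adduct (same sense as the parent propanal/β-nitrostyrene case) and sets the future C1 and C2 together.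

**Step 6**
Reactants: 10 (2R,3S)-3-(6-ethenyl-2,2-diphenyl-1,3-benzodioxol-5-yl)-4-nitro-2-(prop-2-en-1-yl)butanal
Product: 11 (2R,3S)-3-(6-ethenyl-2,2-diphenyl-1,3-benzodioxol-5-yl)-4-nitro-2-(prop-2-en-1-yl)butanoic acid
Conditions: NaClO2, NaH2PO4, 2-methyl-2-butene (20 equiv), t-BuOH/H2O, 0 °C to rt
Reagents that add atoms: NaClO2 (sodium chlorite), [Na+].[O-]Cl=O
Why: Pinnick oxidation converts the epimerizable α-branched aldehyde to the acid without touching C2, while the alkene scavenger protects both alkenes and the electron-rich ring from HOCl.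

**Step 7**
Reactants: 11 (2R,3S)-3-(6-ethenyl-2,2-diphenyl-1,3-benzodioxol-5-yl)-4-nitro-2-(prop-2-en-1-yl)butanoic acid
Product: 12 tert-butyl (2R,3S)-3-(6-ethenyl-2,2-diphenyl-1,3-benzodioxol-5-yl)-4-nitro-2-(prop-2-en-1-yl)butanoate
Conditions: tert-butyl 2,2,2-trichloroacetimidate (TBTA, 2.5 equiv), CH2Cl2/cyclohexane, rt, 16 h; chromatography removes the minor anti isomer
Reagents that add atoms: tert-butyl 2,2,2-trichloroacetimidate, CC(C)(C)OC(=N)C(Cl)(Cl)Cl
Why: Imidate esterification (tert-butyl transfer to the acid under self-catalysis) needs no base, so the nitroalkane and the C2 centre are not disturbed.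

**Step 8**
Reactants: 12 tert-butyl (2R,3S)-3-(6-ethenyl-2,2-diphenyl-1,3-benzodioxol-5-yl)-4-nitro-2-(prop-2-en-1-yl)butanoate
Product: 14 tert-butyl (1S,2S)-6,7-(diphenylmethylenedioxy)-3-formyl-1-(nitromethyl)-1,2-dihydronaphthalene-2-carboxylate, via dialdehyde 13 (not isolated)
Conditions: OsO4 (2 mol%), NaIO4 (5 equiv), 2,6-lutidine, dioxane/H2O (3:1), rt; then Bn2NH·CF3CO2H (20 mol%), toluene, 45 °C
Reagents that add atoms: NaIO4 (sodium periodate), [Na+].[O-]I(=O)(=O)=O; OsO4 (catalytic oxygen carrier), O=[Os](=O)(=O)=O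
Why: Lemieux–Johnson cleavage turns both terminal alkenes into aldehydes and an enamine-mediated intramolecular aldol condensation of the only enolizable aldehyde onto the aryl aldehyde closes ring B as the conjugated enal, the ammonium salt being too weakly basic for Henry side reactions or epimerization.

**Step 9**
Reactants: 14 tert-butyl (1S,2S)-6,7-(diphenylmethylenedioxy)-3-formyl-1-(nitromethyl)-1,2-dihydronaphthalene-2-carboxylate
Product: 15 (1S,2S)-2-(tert-butoxycarbonyl)-6,7-(diphenylmethylenedioxy)-1-(nitromethyl)-1,2-dihydronaphthalene-3-carboxylic acid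
Conditions: NaClO2, NaH2PO4, 2-methyl-2-butene, t-BuOH/H2O, 0 °C to rt
Reagents that add atoms: NaClO2 (sodium chlorite), [Na+].[O-]Cl=O
Why: Pinnick oxidation is the standard mild way to take an α,β-unsaturated aldehyde to the acrylic acid without moving the double bond.

**Step 10**
Reactants: 15 (1S,2S)-2-(tert-butoxycarbonyl)-6,7-(diphenylmethylenedioxy)-1-(nitromethyl)-1,2-dihydronaphthalene-3-carboxylic acid
Product: 16 di-tert-butyl (1S,2S)-6,7-(diphenylmethylenedioxy)-1-(nitromethyl)-1,2-dihydronaphthalene-2,3-dicarboxylate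
Conditions: TBTA (2.5 equiv), CH2Cl2/cyclohexane, rt
Reagents that add atoms: tert-butyl 2,2,2-trichloroacetimidate, CC(C)(C)OC(=N)C(Cl)(Cl)Cl
Why: Base-free imidate esterification again, giving a diester that can be removed by acid at the end.

**Step 11**
Reactants: 16 di-tert-butyl (1S,2S)-6,7-(diphenylmethylenedioxy)-1-(nitromethyl)-1,2-dihydronaphthalene-2,3-dicarboxylate
Product: 17 (1S,2S)-2,3-bis(tert-butoxycarbonyl)-6,7-(diphenylmethylenedioxy)-1,2-dihydronaphthalene-1-carboxylic acid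
Conditions: NaNO2 (3 equiv), AcOH (10 equiv), DMSO, 35 °C
Reagents that add atoms: NaNO2 (sodium nitrite), [Na+].[O-]N=O
Why: Mioskowski's nitrite/acetic acid oxidation (a Nef-type conversion through the nitrolic acid and nitrile oxide) turns the primary nitro group into the carboxylic acid under weakly acidic conditions that spare the esters, the ketal and the C1 centre.

**Step 12**
Reactants: 17 (1S,2S)-2,3-bis(tert-butoxycarbonyl)-6,7-(diphenylmethylenedioxy)-1,2-dihydronaphthalene-1-carboxylic acid; 18 3-tert-butoxy-3-oxopropanoic acid (mono-tert-butyl malonate)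
Product: 20 di-tert-butyl (1S,2S)-1-(3-tert-butoxy-3-oxopropanoyl)-6,7-(diphenylmethylenedioxy)-1,2-dihydronaphthalene-2,3-dicarboxylate, via acyl imidazolide 19 (not isolated)
Conditions: CDI (1.2 equiv), THF, rt; then 18 (2 equiv), MgCl2 (2 equiv), Et3N (4 equiv), THF/MeCN, rt to 40 °C; aq. citric acid
Reagents that add atoms: 1,1'-carbonyldiimidazole, O=C(n1ccnc1)n1ccnc1 (its imidazol-1-yl group sits in 19 only; none of its atoms remain in 20)
Why: Masamune–Brooks homologation, a decarboxylative crossed Claisen condensation of the magnesium malonate half-ester with the acyl imidazolide, gives the β-keto ester, which stays as its magnesium enolate so that C1 is not enolized.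

**Step 13**
Reactants: 20 di-tert-butyl (1S,2S)-1-(3-tert-butoxy-3-oxopropanoyl)-6,7-(diphenylmethylenedioxy)-1,2-dihydronaphthalene-2,3-dicarboxylate
Product: 21 di-tert-butyl (1S,2S)-1-[(Z)-3-tert-butoxy-3-oxo-1-(trifluoromethylsulfonyloxy)prop-1-en-1-yl]-6,7-(diphenylmethylenedioxy)-1,2-dihydronaphthalene-2,3-dicarboxylate
Conditions: Tf2O (1.5 equiv), sat. aq. LiOH, toluene, 5 °C
Reagents that add atoms: trifluoromethanesulfonic anhydride, O=S(=O)(OS(=O)(=O)C(F)(F)F)C(F)(F)F
Why: O-Sulfonylation of the chelated lithium Z-enolate of the β-keto ester gives the Z enol triflate (triflate cis to the ester), the geometry needed for the later lactonization, and only the most acidic proton is removed.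

**Step 14**
Reactants: 22 2-acetamidoacrylic acid
Product: 23 tert-butyl 2-acetamidoacrylate
Conditions: TBTA (2 equiv), CH2Cl2/THF, rt
Reagents that add atoms: tert-butyl 2,2,2-trichloroacetimidate, CC(C)(C)OC(=N)C(Cl)(Cl)Cl
Why: Imidate esterification gives an acid-labile, chromatographable Heck partner that serves as a masked pyruvate.

**Step 15**
Reactants: 21 di-tert-butyl (1S,2S)-1-[(Z)-3-tert-butoxy-3-oxo-1-(trifluoromethylsulfonyloxy)prop-1-en-1-yl]-6,7-(diphenylmethylenedioxy)-1,2-dihydronaphthalene-2,3-dicarboxylate; 23 tert-butyl 2-acetamidoacrylate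
Product: 24 di-tert-butyl (2Z,4Z)-5-acetamido-3-[(1R,2S)-2,3-bis(tert-butoxycarbonyl)-6,7-(diphenylmethylenedioxy)-1,2-dihydronaphthalen-1-yl]hexa-2,4-dienedioate
Conditions: Pd(OAc)2 (10 mol%), n-Bu4NCl (1 equiv), NaHCO3 (2.5 equiv), 23 (2 equiv), DMF, 60 °C, Ar
Reagents that add atoms: none
Why: Mizoroki–Heck reaction under Jeffery conditions, in which zerovalent palladium inserts into the electron-poor enol triflate with retention, the acrylate inserts at its CH2 terminus and β-hydride elimination gives the dienamide, while the weak base avoids elimination of triflic acid and epimerization.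

**Step 16**
Reactants: 24 di-tert-butyl (2Z,4Z)-5-acetamido-3-[(1R,2S)-2,3-bis(tert-butoxycarbonyl)-6,7-(diphenylmethylenedioxy)-1,2-dihydronaphthalen-1-yl]hexa-2,4-dienedioate
Product: 25 (1R,2S)-1-(6-carboxy-2-oxo-2H-pyran-4-yl)-6,7-dihydroxy-1,2-dihydronaphthalene-2,3-dicarboxylic acid
Conditions: 6 M aq. HCl/AcOH (1:1), 65 °C, Ar; evaporate; C18 chromatography (H2O/MeCN, 0.1% HCO2H)
Reagents that add atoms: water, O
Why: Acidolysis removes the four tert-butyl groups and the ketal and hydrolyses the enamide to the 2-oxo acid, whose enol lactonizes onto the cis carboxyl (the classical oxalocrotonate-to-pyrone cyclization), all without base so that C1 and C2 keep their configuration.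

**Compound list**
1 | 2-bromo-4,5-dimethoxybenzaldehyde | COc1cc(C=O)c(Br)cc1OC | starting material
2 | 2-bromo-4,5-dihydroxybenzaldehyde | Oc1cc(C=O)c(Br)cc1O | intermediate
3 | dichlorodiphenylmethane | ClC(Cl)(c1ccccc1)c1ccccc1 | starting material
4 | 6-bromo-2,2-diphenyl-1,3-benzodioxole-5-carbaldehyde | O=Cc1cc2OC(c3ccccc3)(c3ccccc3)Oc2cc1Br | intermediate
5 | 4,4,5,5-tetramethyl-2-vinyl-1,3,2-dioxaborolane | C=CB1OC(C)(C)C(C)(C)O1 | starting material
6 | 6-ethenyl-2,2-diphenyl-1,3-benzodioxole-5-carbaldehyde | C=Cc1cc2OC(c3ccccc3)(c3ccccc3)Oc2cc1C=O | intermediate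
7 | nitromethane | C[N+](=O)[O-] | starting material
8 | 6-ethenyl-5-[(E)-2-nitroethenyl]-2,2-diphenyl-1,3-benzodioxole | C=Cc1cc2OC(c3ccccc3)(c3ccccc3)Oc2cc1/C=C/[N+](=O)[O-] | intermediate
9 | pent-4-enal | C=CCCC=O | starting material
10 | (2R,3S)-3-(6-ethenyl-2,2-diphenyl-1,3-benzodioxol-5-yl)-4-nitro-2-(prop-2-en-1-yl)butanal | C=Cc1cc2OC(c3ccccc3)(c3ccccc3)Oc2cc1[C@@H](C[N+](=O)[O-])[C@@H](CC=C)C=O | intermediate
11 | (2R,3S)-3-(6-ethenyl-2,2-diphenyl-1,3-benzodioxol-5-yl)-4-nitro-2-(prop-2-en-1-yl)butanoic acid | C=Cc1cc2OC(c3ccccc3)(c3ccccc3)Oc2cc1[C@@H](C[N+](=O)[O-])[C@@H](CC=C)C(=O)O | intermediate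
12 | tert-butyl (2R,3S)-3-(6-ethenyl-2,2-diphenyl-1,3-benzodioxol-5-yl)-4-nitro-2-(prop-2-en-1-yl)butanoate | C=Cc1cc2OC(c3ccccc3)(c3ccccc3)Oc2cc1[C@@H](C[N+](=O)[O-])[C@@H](CC=C)C(=O)OC(C)(C)C | intermediate
13 | tert-butyl (2R,3S)-3-(6-formyl-2,2-diphenyl-1,3-benzodioxol-5-yl)-4-nitro-2-(2-oxoethyl)butanoate | O=Cc1cc2OC(c3ccccc3)(c3ccccc3)Oc2cc1[C@@H](C[N+](=O)[O-])[C@@H](CC=O)C(=O)OC(C)(C)C | intermediate
14 | tert-butyl (1S,2S)-6,7-(diphenylmethylenedioxy)-3-formyl-1-(nitromethyl)-1,2-dihydronaphthalene-2-carboxylate | O=CC1=Cc2cc3OC(c4ccccc4)(c4ccccc4)Oc3cc2[C@@H](C[N+](=O)[O-])[C@@H]1C(=O)OC(C)(C)C | intermediate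
15 | (1S,2S)-2-(tert-butoxycarbonyl)-6,7-(diphenylmethylenedioxy)-1-(nitromethyl)-1,2-dihydronaphthalene-3-carboxylic acid | OC(=O)C1=Cc2cc3OC(c4ccccc4)(c4ccccc4)Oc3cc2[C@@H](C[N+](=O)[O-])[C@@H]1C(=O)OC(C)(C)C | intermediate
16 | di-tert-butyl (1S,2S)-6,7-(diphenylmethylenedioxy)-1-(nitromethyl)-1,2-dihydronaphthalene-2,3-dicarboxylate | CC(C)(C)OC(=O)C1=Cc2cc3OC(c4ccccc4)(c4ccccc4)Oc3cc2[C@@H](C[N+](=O)[O-])[C@@H]1C(=O)OC(C)(C)C | intermediate
17 | (1S,2S)-2,3-bis(tert-butoxycarbonyl)-6,7-(diphenylmethylenedioxy)-1,2-dihydronaphthalene-1-carboxylic acid | CC(C)(C)OC(=O)C1=Cc2cc3OC(c4ccccc4)(c4ccccc4)Oc3cc2[C@@H](C(=O)O)[C@@H]1C(=O)OC(C)(C)C | intermediate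
18 | 3-tert-butoxy-3-oxopropanoic acid (mono-tert-butyl malonate) | OC(=O)CC(=O)OC(C)(C)C | starting material
19 | di-tert-butyl (1S,2S)-6,7-(diphenylmethylenedioxy)-1-(1H-imidazol-1-ylcarbonyl)-1,2-dihydronaphthalene-2,3-dicarboxylate | CC(C)(C)OC(=O)C1=Cc2cc3OC(c4ccccc4)(c4ccccc4)Oc3cc2[C@@H](C(=O)n5ccnc5)[C@@H]1C(=O)OC(C)(C)C | intermediate
20 | di-tert-butyl (1S,2S)-1-(3-tert-butoxy-3-oxopropanoyl)-6,7-(diphenylmethylenedioxy)-1,2-dihydronaphthalene-2,3-dicarboxylate | CC(C)(C)OC(=O)C1=Cc2cc3OC(c4ccccc4)(c4ccccc4)Oc3cc2[C@@H](C(=O)CC(=O)OC(C)(C)C)[C@@H]1C(=O)OC(C)(C)C | intermediate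
21 | di-tert-butyl (1S,2S)-1-[(Z)-3-tert-butoxy-3-oxo-1-(trifluoromethylsulfonyloxy)prop-1-en-1-yl]-6,7-(diphenylmethylenedioxy)-1,2-dihydronaphthalene-2,3-dicarboxylate | CC(C)(C)OC(=O)C1=Cc2cc3OC(c4ccccc4)(c4ccccc4)Oc3cc2[C@@H](/C(OS(=O)(=O)C(F)(F)F)=C/C(=O)OC(C)(C)C)[C@@H]1C(=O)OC(C)(C)C | intermediate
22 | 2-acetamidoacrylic acid | CC(=O)NC(=C)C(=O)O | starting material
23 | tert-butyl 2-acetamidoacrylate | CC(=O)NC(=C)C(=O)OC(C)(C)C | intermediate
24 | di-tert-butyl (2Z,4Z)-5-acetamido-3-[(1R,2S)-2,3-bis(tert-butoxycarbonyl)-6,7-(diphenylmethylenedioxy)-1,2-dihydronaphthalen-1-yl]hexa-2,4-dienedioate | CC(C)(C)OC(=O)C1=Cc2cc3OC(c4ccccc4)(c4ccccc4)Oc3cc2[C@@H](/C(=C/C(=O)OC(C)(C)C)/C=C(\NC(C)=O)C(=O)OC(C)(C)C)[C@@H]1C(=O)OC(C)(C)C | intermediate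
25 | (1R,2S)-1-(6-carboxy-2-oxo-2H-pyran-4-yl)-6,7-dihydroxy-1,2-dihydronaphthalene-2,3-dicarboxylic acid | O=C(O)C1=Cc2cc(O)c(O)cc2[C@@H](c2cc(C(=O)O)oc(=O)c2)[C@@H]1C(=O)O | target

**Step count**
Total: 16 steps. Longest linear sequence: 15 steps (steps 1 to 13, 15 and 16; step 14 is a side branch).

**Three steps most likely to fail**

Step 15 (Heck coupling of a hindered enol triflate; loss of triflic acid to an allene or slow insertion are the dangers). The fallback sets out from 21 and 23 and comes back at 24. Compound 21 is borylated with bis(pinacolato)diboron (PdCl2(PPh3)2, PPh3, KOPh, toluene, 50 °C) to the alkenyl pinacol boronate F1. Compound 23 is brominated with N-bromosuccinimide (CH2Cl2, rt, then Et3N) to tert-butyl (Z)-2-acetamido-3-bromoacrylate F2. Suzuki–Miyaura coupling of F1 and F2 (Pd(PPh3)4, K2CO3, dioxane/H2O, 70 °C) then gives 24 with both alkene geometries retained.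

Step 16 (one-pot deprotection, enamide hydrolysis and lactonization; the 2-oxo acid may stay open or the hot acid may damage the dihydronaphthalene). The fallback sets out from 21 and comes back at 25, building the pyrone under neutral conditions so that only a mild deprotection remains. Sonogashira coupling of 21 with tert-butyldimethyl(prop-2-yn-1-yloxy)silane (PdCl2(PPh3)2, CuI, i-Pr2NH, THF, rt) gives the enyne F3. (Ph3P)AuCl/AgSbF6 (5 mol%, CH2Cl2, rt) triggers 6-endo attack of the cis tert-butyl ester carbonyl on the alkyne with loss of 2-methylpropene to give the silyloxymethyl pyrone F4. HF·pyridine (THF, 0 °C) gives the hydroxymethyl pyrone F5. TEMPO (cat.) with PhI(OAc)2 in MeCN/H2O oxidizes it to the pyrone carboxylic acid F6. TFA/H2O (9:1, rt) then removes the two tert-butyl esters and the ketal to give 25.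

Step 11 (nitro to carboxylic acid on a crowded, polyfunctional substrate). The fallback sets out from 16 and comes back at 17. The nitronate (NaOMe, 1 equiv, MeOH, 0 °C) is added to buffered aqueous TiCl3/NH4OAc (McMurry reductive Nef reaction) to give the C1 aldehyde F7. Pinnick oxidation (NaClO2, NaH2PO4, 2-methyl-2-butene, t-BuOH/H2O) then gives 17; any epimerization at C1 returns to the favoured trans-diaxial arrangement.

**Further compounds**
F1 | step 15 | di-tert-butyl (1R,2S)-1-[(E)-3-tert-butoxy-3-oxo-1-(4,4,5,5-tetramethyl-1,3,2-dioxaborolan-2-yl)prop-1-en-1-yl]-6,7-(diphenylmethylenedioxy)-1,2-dihydronaphthalene-2,3-dicarboxylate (boron cis to the ester) | CC(C)(C)OC(=O)C1=Cc2cc3OC(c4ccccc4)(c4ccccc4)Oc3cc2[C@@H](/C(B5OC(C)(C)C(C)(C)O5)=C/C(=O)OC(C)(C)C)[C@@H]1C(=O)OC(C)(C)C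
F2 | step 15 | tert-butyl (Z)-2-acetamido-3-bromoacrylate | Br/C=C(\NC(C)=O)C(=O)OC(C)(C)C
F3 | step 16 | di-tert-butyl (1S,2S)-1-[(Z)-1-tert-butoxy-6-(tert-butyldimethylsilyloxy)-1-oxohex-2-en-4-yn-3-yl]-6,7-(diphenylmethylenedioxy)-1,2-dihydronaphthalene-2,3-dicarboxylate | CC(C)(C)OC(=O)C1=Cc2cc3OC(c4ccccc4)(c4ccccc4)Oc3cc2[C@@H](/C(C#CCO[Si](C)(C)C(C)(C)C)=C/C(=O)OC(C)(C)C)[C@@H]1C(=O)OC(C)(C)C
F4 | step 16 | di-tert-butyl (1R,2S)-1-[6-(tert-butyldimethylsilyloxymethyl)-2-oxo-2H-pyran-4-yl]-6,7-(diphenylmethylenedioxy)-1,2-dihydronaphthalene-2,3-dicarboxylate | CC(C)(C)OC(=O)C1=Cc2cc3OC(c4ccccc4)(c4ccccc4)Oc3cc2[C@@H](c5cc(CO[Si](C)(C)C(C)(C)C)oc(=O)c5)[C@@H]1C(=O)OC(C)(C)C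
F5 | step 16 | di-tert-butyl (1R,2S)-1-[6-(hydroxymethyl)-2-oxo-2H-pyran-4-yl]-6,7-(diphenylmethylenedioxy)-1,2-dihydronaphthalene-2,3-dicarboxylate | CC(C)(C)OC(=O)C1=Cc2cc3OC(c4ccccc4)(c4ccccc4)Oc3cc2[C@@H](c5cc(CO)oc(=O)c5)[C@@H]1C(=O)OC(C)(C)C
F6 | step 16 | 4-[(1R,2S)-2,3-bis(tert-butoxycarbonyl)-6,7-(diphenylmethylenedioxy)-1,2-dihydronaphthalen-1-yl]-2-oxo-2H-pyran-6-carboxylic acid | CC(C)(C)OC(=O)C1=Cc2cc3OC(c4ccccc4)(c4ccccc4)Oc3cc2[C@@H](c5cc(C(=O)O)oc(=O)c5)[C@@H]1C(=O)OC(C)(C)C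
F7 | step 11 | di-tert-butyl (1S,2S)-6,7-(diphenylmethylenedioxy)-1-formyl-1,2-dihydronaphthalene-2,3-dicarboxylate | CC(C)(C)OC(=O)C1=Cc2cc3OC(c4ccccc4)(c4ccccc4)Oc3cc2[C@@H](C=O)[C@@H]1C(=O)OC(C)(C)C
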